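The closed, stirred vessel held L and E, and I had to call its contents at the end of each flask.

| flask | L | E | remark | time |
|---|---|---|---|---|
| beta | 0.10 M | 0.039 M | run made earlier |  |
| epsilon | 0.10 M | 0.084 M | run made earlier |  |
| south | 0.10 M | 0.0500 M |  | 2.0 d |
| north-east | 0.10 M | 0.0800 M |  | 2.0 d |
| west | 0.10 M | 0.120 M |  | 2.0 d |

- beta (time / h: G / %, L / %): 4.00: 14.4, 66.8; 12.0: 11.6, 63.4; 20.0: 12.8, 63.6; 30.0: 12.9, 65.0; 50.0: 11.3, 64.4
- epsilon (time / h: G / %, L / %): 10.0: 21.1, 34.0; 20.0: 18.8, 30.5; 30.0: 17.9, 29.9; 40.0: 17.8, 30.5; 50.0: 16.4, 30.1

(scatter of a reading: 1 percentage point)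

- which of these holds the largest part of the L at the end of south (Q / L / G / Z)
- which of these holds the largest part of the L at the end of north-east (Q / L / G / Z)
- which of these holds the largest part of the L at the end of west (Q / L / G / Z)
- G at the end of south, in percent of the L charged



I reckoned in fractions of the L charged, starting with the main step by itself: L takes E to give G, one E per L. In south E is the limiting reagent, charged in a smaller amount than L, so this step leaves 50.0% of L once E is used up.

Next I added the second exchange. A Z holds a further E that takes no L, so I wrote the balance of E: E charged minus L lost is the spare E, which has to hold the extra E of every Z and Q and any unused E. The beta run's last reading of L gives a spare share, the part of the E charge not spent on taking L, of 8.72%, and the epsilon run gives 16.8%. Both are readings with their scatter.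

Last came what the readings do not show. In beta, 24.3% of the L charged was unread, more than that run's spare E of 3.40%. So I took the unread part to be mainly in forms holding one E, which leaves the balance unchanged.

With the beta share, south keeps 54.4% of L and has spare E of 4.36%. Between the last G readings of the two runs, I put G in south at 12.5%. With the epsilon share, north-east keeps 33.4% of L, above its spare E of 13.4%, so I called L there. West was charged with more E than L, which makes its spare E at least 20.0%, and I called Z.

For south, north-east and west the forecast named L, Z and Z, with G at 14% in south, and it noted that “the E balance is exceeded”. Its call parted from mine in north-east, and its G in south stood higher than mine.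

South ended with G at 12.8%, and L led there; north-east gave L and west Z.

    Z + E ⇌ X + Q (K = 0.280, k = 15.0 M⁻¹ h⁻¹)
    X + G → D (k = 0.310 M⁻¹ h⁻¹)
    G + E ⇌ X + Z (K = 27.0, k = 3.20 M⁻¹ h⁻¹)
    G ⇌ J (K = 1.50, k = 0.440 h⁻¹)
    L + E ⇌ X + G (K = 46.0, k = 6.10 M⁻¹ h⁻¹)

In north-east, L stood at 31.3% and Z at 10.4%. In south, the forms holding one E that went unread were J at 19.5% and D at 9.26%. Put back through the balance, south's L gives a spare share of 8.67%, which is spare E of 4.33%, and Z held 4.08% of it.

A neighbour flask is south with 0.25 M of L. The beta share gives it spare E of 1.74% and L of 81.7%. The flask gave L 80.8% and Z 0.730%.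

The runs stem from a simulated flask from invented constants; the scatter is artificial.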